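The route rests on disconnecting C4–C5 of the oxepinone. The feature exploited is the C5 aryl ketone of the seven-membered ring fused to ring A, which has the carbonyl-bearing C4 next to it and a C3–H one atom further: this is the pattern left when a ring A aldehyde C–H adds across a C3=C4 cinnamate tethered through O1 and the quaternary C2. One rhodium-catalysed hydroacylation therefore closes the oxepinone, forms C4–C5 and sets C3 and C4. The precursor is an enantiopure (E)-3-phenylpent-2-enedioate whose quaternary carbon (later C2) carries a 2-formyl-3,5-dimethoxyphenoxy group, a 4-(methoxymethoxy)phenyl group and a tert-butyl ester; after amide formation a single acidic step unmasks the target.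

Key step: step 8

Assumption: tert-butyl 2-(4-hydroxyphenyl)acetate is taken as a catalogue compound; the oxepine is numbered O1, C2, C3, C4, C5, with C5a to C9a in ring A.

Step 1
Reactants: 1 tert-butyl 2-(4-hydroxyphenyl)acetate
Product: 2 tert-butyl 2-[4-(methoxymethoxy)phenyl]acetate
Conditions: MOMCl, iPr2NEt, CH2Cl2, 0 °C → rt
Reagents that add atoms: chloromethyl methyl ether, COCCl
Why: Phenol O-alkylation with an α-chloro ether under amine base (methoxymethyl ether formation) is routine and leaves the tert-butyl ester untouched.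

Step 2
Reactants: 2 tert-butyl 2-[4-(methoxymethoxy)phenyl]acetate
Product: 3 tert-butyl 2-bromo-2-[4-(methoxymethoxy)phenyl]acetate (racemic)
Conditions: LiN(SiMe3)2, THF, −78 °C; then enolate added to NBS, THF, −78 °C
Reagents that add atoms: N-bromosuccinimide, O=C1CCC(=O)N1Br
Why: Electrophilic α-bromination of the preformed lithium ester enolate, run by inverse addition at low temperature to avoid proton exchange with the more acidic product, should give the benzylic α-bromo ester without exposing the acid-labile ether to HBr.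

Step 3
Reactants: 3 tert-butyl 2-bromo-2-[4-(methoxymethoxy)phenyl]acetate; 4 2-hydroxy-4,6-dimethoxybenzaldehyde
Product: 5 tert-butyl 2-(2-formyl-3,5-dimethoxyphenoxy)-2-[4-(methoxymethoxy)phenyl]acetate (racemic)
Conditions: K2CO3, DMF, rt
Reagents that add atoms: none
Why: In this Williamson ether synthesis the phenoxide of 4 should displace the activated benzylic α-bromo ester by an SN2 path at room temperature, where carbonate is too weak to enolise 5 toward aldol closure on the deactivated aldehyde.

Step 4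
Reactants: 5 tert-butyl 2-(2-formyl-3,5-dimethoxyphenoxy)-2-[4-(methoxymethoxy)phenyl]acetate
Product: 6 tert-butyl 2-[2-(1,3-dioxolan-2-yl)-3,5-dimethoxyphenoxy]-2-[4-(methoxymethoxy)phenyl]acetate (racemic)
Conditions: (Me3SiOCH2)2, Me3SiOTf (10 mol%), CH2Cl2, −78 → −20 °C; Et3N quench
Reagents that add atoms: 1,2-bis(trimethylsilyloxy)ethane, C[Si](C)(C)OCCO[Si](C)(C)C
Why: Silyl-triflate-catalysed acetalisation, driven by formation of hexamethyldisiloxane and free of protic acid, should mask the hindered electron-rich aldehyde while the methoxymethyl ether and tert-butyl ester survive, so that the enolate of the next step cannot add to the ortho aldehyde.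

Step 5
Reactants: 6 tert-butyl 2-[2-(1,3-dioxolan-2-yl)-3,5-dimethoxyphenoxy]-2-[4-(methoxymethoxy)phenyl]acetate; 7 ethyl 3-phenylprop-2-ynoate
Product: 9 5-tert-butyl 1-ethyl (2E)-4-[2-(1,3-dioxolan-2-yl)-3,5-dimethoxyphenoxy]-4-[4-(methoxymethoxy)phenyl]-3-phenylpent-2-enedioate (racemic), via kinetic Z-isomer 8 (not isolated)
Conditions: KOtBu (20 mol%), THF, 0 °C → rt; AcOH; then (PhS)2 (10 mol%), 390 nm light, PhMe, rt
Reagents that add atoms: none
Why: Base-catalysed Michael addition of the tertiary ester enolate to the β-carbon of the ynoate builds the quaternary carbon in a proton-transfer chain, and reversible thiyl-radical addition then equilibrates the kinetic alkene mixture to the E isomer, expected to be the more stable because its ethyl ester avoids the quaternary carbon and lies cis to the twisted phenyl ring.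

Step 6
Reactants: 9 5-tert-butyl 1-ethyl (2E)-4-[2-(1,3-dioxolan-2-yl)-3,5-dimethoxyphenoxy]-4-[4-(methoxymethoxy)phenyl]-3-phenylpent-2-enedioate (racemic)
Product: 10 5-tert-butyl 1-ethyl (2E,4R)-4-[2-(1,3-dioxolan-2-yl)-3,5-dimethoxyphenoxy]-4-[4-(methoxymethoxy)phenyl]-3-phenylpent-2-enedioate
Conditions: preparative HPLC, amylose tris(3,5-dimethylphenylcarbamate) phase, hexane/iPrOH, 0.1% Et3N
Reagents that add atoms: none
Why: Resolution of a configurationally fixed quaternary stereocentre by chromatography on a chiral stationary phase is a dependable way to secure C2, with the basic modifier protecting the acetal and the absolute configuration to be assigned by anomalous-dispersion X-ray analysis or by correlation with the target.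

Step 7
Reactants: 10 5-tert-butyl 1-ethyl (2E,4R)-4-[2-(1,3-dioxolan-2-yl)-3,5-dimethoxyphenoxy]-4-[4-(methoxymethoxy)phenyl]-3-phenylpent-2-enedioate
Product: 11 5-tert-butyl 1-ethyl (2E,4R)-4-(2-formyl-3,5-dimethoxyphenoxy)-4-[4-(methoxymethoxy)phenyl]-3-phenylpent-2-enedioate
Conditions: pyridinium p-toluenesulfonate (cat.), acetone/H2O, rt
Reagents that add atoms: water, O
Why: In this acetal hydrolysis the dioxolane of a 2,4,6-trioxygenated benzaldehyde ionises far more readily than the methoxymethyl aryl ether or the tert-butyl ester, so only the aldehyde should be released, and the quaternary centre cannot epimerise.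

Step 8
Reactants: 11 5-tert-butyl 1-ethyl (2E,4R)-4-(2-formyl-3,5-dimethoxyphenoxy)-4-[4-(methoxymethoxy)phenyl]-3-phenylpent-2-enedioate
Product: 12 2-tert-butyl 4-ethyl (2S,3S,4R)-6,8-dimethoxy-2-[4-(methoxymethoxy)phenyl]-5-oxo-3-phenyl-2,3,4,5-tetrahydro-1-benzoxepine-2,4-dicarboxylate
Conditions: [Rh(nbd)2]BF4 (10 mol%), (R)-DTBM-SEGPHOS (10 mol%), H2 then Ar (gives [Rh((R)-DTBM-SEGPHOS)]BF4); ClCH2CH2Cl, 60 °C
Reagents that add atoms: none
Why: Proposed new method: the cationic monovalent rhodium centre, held by ether O1, should insert into the aldehyde C–H bond, the acyl hydride of trivalent rhodium should bind the C3=C4 alkene and pass hydride to the β-carbon C3 so that rhodium sits on C4 as an ester-stabilised alkyl, and C–C reductive elimination should then join C4 to the acyl carbon C5. The closest known reaction type is the ether- or thioether-directed intramolecular rhodium-catalysed alkene hydroacylation of 2-(allyloxy)benzaldehydes to benzoxepinones, established only for mono- and 1,1-disubstituted unactivated alkenes and not for a β,β-disubstituted acrylate. The seven-membered ring closes in a formal 7-endo-trig sense by reductive elimination from an eight-membered rhodacycle, the six-ring alternative being disfavoured because it would place the acyl group on the fully substituted C3. C3 is set by the alkene face that receives hydride, which the (R)-bisphosphine together with the fixed C2 centre should direct to the side of the tert-butyl ester, leaving phenyl cis to the C2 aryl group, whereas C4 follows from syn addition to the E alkene (ester trans to phenyl) and, as the α-carbon of a β-keto ester, would also settle there by enolisation. The step needs hydride transfer to C3 rather than C4, insertion rather than decarbonylation, and one C3 face: the conjugate polarity of the acrylate and the quaternary C2 should secure the first, O1 chelation the second, and the ligand enantiomer matched to C2 the third.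

Step 9
Reactants: 13 1,4-dioxane-2,5-diol (glycolaldehyde dimer); 14 ethyl 2-(triphenyl-λ5-phosphanylidene)propanoate
Product: 15 ethyl (2E)-4-hydroxy-2-methylbut-2-enoate
Conditions: CH2Cl2, 40 °C
Reagents that add atoms: none
Why: Wittig reaction of the ester-stabilised, α-branched ylide with glycolaldehyde released from its dimer should give the E trisubstituted enoate, as such ylides reliably do.

Step 10
Reactants: 15 ethyl (2E)-4-hydroxy-2-methylbut-2-enoate
Product: 16 (2E)-4-hydroxy-2-methylbut-2-enoic acid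
Conditions: LiOH·H2O, THF/H2O, rt; then 1 M HCl
Reagents that add atoms: lithium hydroxide, [Li+].[OH-]
Why: Saponification of the ethyl ester followed by acidification should give the acid, which cannot lactonise because the hydroxymethyl group is trans to the carboxyl group.

Step 11
Reactants: 16 (2E)-4-hydroxy-2-methylbut-2-enoic acid; 17 tert-butyl N-(4-aminobutyl)carbamate
Product: 18 tert-butyl N-{4-[(2E)-4-hydroxy-2-methylbut-2-enamido]butyl}carbamate
Conditions: EDC·HCl, HOBt, iPr2NEt, CH2Cl2/DMF, 0 °C → rt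
Reagents that add atoms: none
Why: Carbodiimide-mediated amide coupling through the hydroxybenzotriazole ester acylates the primary amine of 17 much faster than the primary hydroxyl group, so the alcohol needs no protection.

Step 12
Reactants: 18 tert-butyl N-{4-[(2E)-4-hydroxy-2-methylbut-2-enamido]butyl}carbamate
Product: 19 (2E)-N-(4-aminobutyl)-4-hydroxy-2-methylbut-2-enamide
Conditions: HCl (4 M in dioxane), 0 °C → rt; then K2CO3, MeOH, filter
Reagents that add atoms: none
Why: Acidolytic cleavage of the tert-butyl carbamate with loss of isobutene and carbon dioxide, followed by neutralisation, should free the primary amine without affecting the conjugated amide or the electron-poor allylic alcohol.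

Step 13
Reactants: 12 2-tert-butyl 4-ethyl (2S,3S,4R)-6,8-dimethoxy-2-[4-(methoxymethoxy)phenyl]-5-oxo-3-phenyl-2,3,4,5-tetrahydro-1-benzoxepine-2,4-dicarboxylate; 19 (2E)-N-(4-aminobutyl)-4-hydroxy-2-methylbut-2-enamide
Product: 20 tert-butyl (2S,3S,4R)-4-({4-[(2E)-4-hydroxy-2-methylbut-2-enamido]butyl}carbamoyl)-6,8-dimethoxy-2-[4-(methoxymethoxy)phenyl]-5-oxo-3-phenyl-2,3,4,5-tetrahydro-1-benzoxepine-2-carboxylate
Conditions: DMAP (30 mol%), PhMe/1,4-dioxane, 105 °C, 5 Å molecular sieves
Reagents that add atoms: none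
Why: Thermal aminolysis of a β-keto ester, which runs through an acylketene open only to the enolisable C4 ester, should convert the ethyl ester into the amide while the hindered tert-butyl ester at C2 and the doubly ortho-substituted C5 ketone stay intact, and C4 is re-protonated under thermodynamic control trans to the C3 phenyl group.

Step 14
Reactants: 20 tert-butyl (2S,3S,4R)-4-({4-[(2E)-4-hydroxy-2-methylbut-2-enamido]butyl}carbamoyl)-6,8-dimethoxy-2-[4-(methoxymethoxy)phenyl]-5-oxo-3-phenyl-2,3,4,5-tetrahydro-1-benzoxepine-2-carboxylate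
Product: 21 (2S,3S,4R)-4-({4-[(2E)-4-hydroxy-2-methylbut-2-enamido]butyl}carbamoyl)-2-(4-hydroxyphenyl)-6,8-dimethoxy-5-oxo-3-phenyl-2,3,4,5-tetrahydro-1-benzoxepine-2-carboxylic acid (CNP0300324.1)
Conditions: TFA/CH2Cl2/H2O, anisole, 0 °C → rt; then MeOH/pH 7 buffer, rt
Reagents that add atoms: none
Why: Acidolysis cleaves the tert-butyl ester (loss of isobutene) and the methoxymethyl aryl ether (acetal hydrolysis) in one operation, which avoids any basic ester hydrolysis that could open the β-keto amide by retro-Claisen cleavage or expel the ring A phenoxide from C2, and no stereocentre is touched.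

Compound list
1 | tert-butyl 2-(4-hydroxyphenyl)acetate | CC(C)(C)OC(=O)Cc1ccc(O)cc1 | starting material
2 | tert-butyl 2-[4-(methoxymethoxy)phenyl]acetate | CC(C)(C)OC(=O)Cc1ccc(OCOC)cc1 | intermediate
3 | tert-butyl 2-bromo-2-[4-(methoxymethoxy)phenyl]acetate (racemic) | CC(C)(C)OC(=O)C(Br)c1ccc(OCOC)cc1 | intermediate
4 | 2-hydroxy-4,6-dimethoxybenzaldehyde | COc1cc(O)c(C=O)c(OC)c1 | starting material
5 | tert-butyl 2-(2-formyl-3,5-dimethoxyphenoxy)-2-[4-(methoxymethoxy)phenyl]acetate (racemic) | COc1cc(OC)c(C=O)c(c1)OC(C(=O)OC(C)(C)C)c1ccc(OCOC)cc1 | intermediate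
6 | tert-butyl 2-[2-(1,3-dioxolan-2-yl)-3,5-dimethoxyphenoxy]-2-[4-(methoxymethoxy)phenyl]acetate (racemic) | COc1cc(OC)c(C2OCCO2)c(c1)OC(C(=O)OC(C)(C)C)c1ccc(OCOC)cc1 | intermediate
7 | ethyl 3-phenylprop-2-ynoate | CCOC(=O)C#Cc1ccccc1 | starting material
8 | 5-tert-butyl 1-ethyl (2Z)-4-[2-(1,3-dioxolan-2-yl)-3,5-dimethoxyphenoxy]-4-[4-(methoxymethoxy)phenyl]-3-phenylpent-2-enedioate (racemic) | COc1cc(OC)c(C2OCCO2)c(c1)OC(C(=O)OC(C)(C)C)(c1ccc(OCOC)cc1)/C(c1ccccc1)=C\C(=O)OCC | intermediate
9 | 5-tert-butyl 1-ethyl (2E)-4-[2-(1,3-dioxolan-2-yl)-3,5-dimethoxyphenoxy]-4-[4-(methoxymethoxy)phenyl]-3-phenylpent-2-enedioate (racemic) | COc1cc(OC)c(C2OCCO2)c(c1)OC(C(=O)OC(C)(C)C)(c1ccc(OCOC)cc1)/C(c1ccccc1)=C/C(=O)OCC | intermediate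
10 | 5-tert-butyl 1-ethyl (2E,4R)-4-[2-(1,3-dioxolan-2-yl)-3,5-dimethoxyphenoxy]-4-[4-(methoxymethoxy)phenyl]-3-phenylpent-2-enedioate | COc1cc(OC)c(C2OCCO2)c(c1)O[C@](C(=O)OC(C)(C)C)(c1ccc(OCOC)cc1)/C(c1ccccc1)=C/C(=O)OCC | intermediate
11 | 5-tert-butyl 1-ethyl (2E,4R)-4-(2-formyl-3,5-dimethoxyphenoxy)-4-[4-(methoxymethoxy)phenyl]-3-phenylpent-2-enedioate | COc1cc(OC)c(C=O)c(c1)O[C@](C(=O)OC(C)(C)C)(c1ccc(OCOC)cc1)/C(c1ccccc1)=C/C(=O)OCC | intermediate
12 | 2-tert-butyl 4-ethyl (2S,3S,4R)-6,8-dimethoxy-2-[4-(methoxymethoxy)phenyl]-5-oxo-3-phenyl-2,3,4,5-tetrahydro-1-benzoxepine-2,4-dicarboxylate | COc1cc(OC)c2c(c1)O[C@](C(=O)OC(C)(C)C)(c1ccc(OCOC)cc1)[C@H](c1ccccc1)[C@@H](C(=O)OCC)C2=O | intermediate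
13 | 1,4-dioxane-2,5-diol (glycolaldehyde dimer) | OC1COC(O)CO1 | starting material
14 | ethyl 2-(triphenyl-λ5-phosphanylidene)propanoate | CCOC(=O)C(C)=P(c1ccccc1)(c1ccccc1)c1ccccc1 | starting material
15 | ethyl (2E)-4-hydroxy-2-methylbut-2-enoate | CCOC(=O)/C(C)=C/CO | intermediate
16 | (2E)-4-hydroxy-2-methylbut-2-enoic acid | OC(=O)/C(C)=C/CO | intermediate
17 | tert-butyl N-(4-aminobutyl)carbamate | NCCCCNC(=O)OC(C)(C)C | starting material
18 | tert-butyl N-{4-[(2E)-4-hydroxy-2-methylbut-2-enamido]butyl}carbamate | CC(C)(C)OC(=O)NCCCCNC(=O)/C(C)=C/CO | intermediate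
19 | (2E)-N-(4-aminobutyl)-4-hydroxy-2-methylbut-2-enamide | NCCCCNC(=O)/C(C)=C/CO | intermediate
20 | tert-butyl (2S,3S,4R)-4-({4-[(2E)-4-hydroxy-2-methylbut-2-enamido]butyl}carbamoyl)-6,8-dimethoxy-2-[4-(methoxymethoxy)phenyl]-5-oxo-3-phenyl-2,3,4,5-tetrahydro-1-benzoxepine-2-carboxylate | COc1cc(OC)c2c(c1)O[C@](C(=O)OC(C)(C)C)(c1ccc(OCOC)cc1)[C@H](c1ccccc1)[C@@H](C(=O)NCCCCNC(=O)/C(C)=C/CO)C2=O | intermediate
21 | (2S,3S,4R)-4-({4-[(2E)-4-hydroxy-2-methylbut-2-enamido]butyl}carbamoyl)-2-(4-hydroxyphenyl)-6,8-dimethoxy-5-oxo-3-phenyl-2,3,4,5-tetrahydro-1-benzoxepine-2-carboxylic acid | COc1cc(OC)c2c(c1)O[C@](C(=O)O)(c1ccc(O)cc1)[C@H](c1ccccc1)[C@@H](C(=O)NCCCCNC(=O)/C(C)=C/CO)C2=O | target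

Total step count: 14 (steps 1–8, 13 and 14 on the main line; steps 9–12 for the side-chain amine).
Longest linear sequence: 10 steps (1 → 2 → 3 → 5 → 6 → 9 → 10 → 11 → 12 → 20 → 21).

Steps most likely to fail

Step 8. The hindered, electron-poor trisubstituted alkene may not insert into the acyl rhodium hydride, so that decarbonylation or simple recovery of aldehyde takes over, or hydride may be delivered to the wrong face of C3. The fallback closes the same C4–C5 bond by an aldol reaction, using known chemistry only. Setting out from acetal 10, copper hydride conjugate reduction under chiral bisphosphine control (Cu(OAc)2, the DTBM-SEGPHOS enantiomer that delivers hydride to the required face, polymethylhydrosiloxane, tBuOH, PhMe) would give 1-tert-butyl 5-ethyl (2S,3S)-2-[2-(1,3-dioxolan-2-yl)-3,5-dimethoxyphenoxy]-2-[4-(methoxymethoxy)phenyl]-3-phenylpentanedioate F1. Acetal hydrolysis as in step 7 would then give 1-tert-butyl 5-ethyl (2S,3S)-2-(2-formyl-3,5-dimethoxyphenoxy)-2-[4-(methoxymethoxy)phenyl]-3-phenylpentanedioate F2. LiN(SiMe3)2 in THF at −78 °C would form the ethyl ester enolate, which should add to the non-enolisable aldehyde to give 2-tert-butyl 4-ethyl (2S,3S)-5-hydroxy-6,8-dimethoxy-2-[4-(methoxymethoxy)phenyl]-3-phenyl-2,3,4,5-tetrahydro-1-benzoxepine-2,4-dicarboxylate F3 as a mixture at C4 and C5. Dess–Martin oxidation of the alcohol would return the route to 12, with C4 settling trans to phenyl by enolisation.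

Step 5. The hindered, weakly acidic tertiary enolate may add too slowly to the β-aryl ynoate, so that base-induced oligomerisation of 7 competes, or the alkene equilibration may stall short of the E isomer. The fallback uses a stronger acceptor and adjusts the oxidation level afterwards. Setting out from 6, the same catalytic-base Michael addition to the far more electrophilic 3-phenylprop-2-ynal, followed by the same thiyl-radical equilibration, would give tert-butyl (3E)-2-[2-(1,3-dioxolan-2-yl)-3,5-dimethoxyphenoxy]-2-[4-(methoxymethoxy)phenyl]-5-oxo-3-phenylpent-3-enoate F4. Carbene-catalysed oxidative esterification of the enal (1,3-dimesitylimidazolium chloride, DBU, MnO2, EtOH) would then give the ethyl ester and return to 9.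

Step 13. Acyl transfer may stall because the polar hydroxy amine 19 dissolves poorly in the hot non-polar medium and its hydroxyl group competes for the acylketene, while prolonged heating degrades 12. The fallback assembles the bisamide on the core instead. Setting out from 12, thermal aminolysis with the lipophilic, hydroxyl-free amine 17 (DMAP, PhMe, 105 °C) would give tert-butyl (2S,3S,4R)-4-({4-[(tert-butoxycarbonyl)amino]butyl}carbamoyl)-6,8-dimethoxy-2-[4-(methoxymethoxy)phenyl]-5-oxo-3-phenyl-2,3,4,5-tetrahydro-1-benzoxepine-2-carboxylate F5. TFA/CH2Cl2/H2O would remove both tert-butyl groups and the methoxymethyl ether to give (2S,3S,4R)-4-[(4-aminobutyl)carbamoyl]-2-(4-hydroxyphenyl)-6,8-dimethoxy-5-oxo-3-phenyl-2,3,4,5-tetrahydro-1-benzoxepine-2-carboxylic acid F6. Selective N-acylation of its primary amine in THF/aqueous NaHCO3 with 2,5-dioxopyrrolidin-1-yl (2E)-4-hydroxy-2-methylbut-2-enoate F7, made from 16 with N-hydroxysuccinimide and EDC·HCl and used at once, would come back to the route at target 21.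

Further compounds
F1 | step 8 | 1-tert-butyl 5-ethyl (2S,3S)-2-[2-(1,3-dioxolan-2-yl)-3,5-dimethoxyphenoxy]-2-[4-(methoxymethoxy)phenyl]-3-phenylpentanedioate | COc1cc(OC)c(C2OCCO2)c(c1)O[C@](C(=O)OC(C)(C)C)(c1ccc(OCOC)cc1)[C@H](c1ccccc1)CC(=O)OCC
F2 | step 8 | 1-tert-butyl 5-ethyl (2S,3S)-2-(2-formyl-3,5-dimethoxyphenoxy)-2-[4-(methoxymethoxy)phenyl]-3-phenylpentanedioate | COc1cc(OC)c(C=O)c(c1)O[C@](C(=O)OC(C)(C)C)(c1ccc(OCOC)cc1)[C@H](c1ccccc1)CC(=O)OCC
F3 | step 8 | 2-tert-butyl 4-ethyl (2S,3S)-5-hydroxy-6,8-dimethoxy-2-[4-(methoxymethoxy)phenyl]-3-phenyl-2,3,4,5-tetrahydro-1-benzoxepine-2,4-dicarboxylate (mixture at C4 and C5) | COc1cc(OC)c2c(c1)O[C@](C(=O)OC(C)(C)C)(c1ccc(OCOC)cc1)[C@H](c1ccccc1)C(C(=O)OCC)C2O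
F4 | step 5 | tert-butyl (3E)-2-[2-(1,3-dioxolan-2-yl)-3,5-dimethoxyphenoxy]-2-[4-(methoxymethoxy)phenyl]-5-oxo-3-phenylpent-3-enoate (racemic) | COc1cc(OC)c(C2OCCO2)c(c1)OC(C(=O)OC(C)(C)C)(c1ccc(OCOC)cc1)/C(c1ccccc1)=C/C=O
F5 | step 13 | tert-butyl (2S,3S,4R)-4-({4-[(tert-butoxycarbonyl)amino]butyl}carbamoyl)-6,8-dimethoxy-2-[4-(methoxymethoxy)phenyl]-5-oxo-3-phenyl-2,3,4,5-tetrahydro-1-benzoxepine-2-carboxylate | COc1cc(OC)c2c(c1)O[C@](C(=O)OC(C)(C)C)(c1ccc(OCOC)cc1)[C@H](c1ccccc1)[C@@H](C(=O)NCCCCNC(=O)OC(C)(C)C)C2=O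
F6 | step 13 | (2S,3S,4R)-4-[(4-aminobutyl)carbamoyl]-2-(4-hydroxyphenyl)-6,8-dimethoxy-5-oxo-3-phenyl-2,3,4,5-tetrahydro-1-benzoxepine-2-carboxylic acid | COc1cc(OC)c2c(c1)O[C@](C(=O)O)(c1ccc(O)cc1)[C@H](c1ccccc1)[C@@H](C(=O)NCCCCN)C2=O
F7 | step 13 | 2,5-dioxopyrrolidin-1-yl (2E)-4-hydroxy-2-methylbut-2-enoate | O=C1CCC(=O)N1OC(=O)/C(C)=C/CO
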